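**Plan**

Ring labels: A = trioxygenated ring bearing the ether to ring B; B = para-phenylene; C = second trioxygenated ring (C1–CH2, C3–O–ring D, C4–OH, C5–OH); D = meta-phenylene.
Retrosynthesis, in order: three O-methyl groups (ring A ×2, ring C C5); ring C C4–OH back to C4–H; the macrocycle at the ring C C3–O(ring D) bond, giving a ring D phenol and a ring C aryne C3≡C4; the B–CH2CH2–C and A–CH2CH2–D bridges (B-alkyl Suzuki–Miyaura); the ring A–O–ring B ether (SNAr).
Forward: SNAr joins A and B; the D arene and then the C arene are attached by hydroboration/cross-coupling; ring C becomes an o-silylaryl triflate (C3–OTf, C4–SiMe3); fluoride closes the 19-membered ring; C4 is hydroxylated; demethylation ends the route.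
Enabling feature: in ring C the ether carbon C3 is meta to the C5 oxygen with C4 between them, so the aryne C3≡C4 is a 3-alkoxyaryne. Its C5–OMe sends the phenoxide oxygen to C3 and leaves C4, flanked by two oxygens, as the site of the later lithiation.
Stereochemistry: the target has no stereocentre and no stereogenic double bond, so none has to be set.

Key step: step 11

Remarks: Compounds 1, 2, 5 and 11 (and 4-bromo-2-methoxyphenol, used only in fallbacks) are taken as commercial. The macrocycle is treated as conformationally mobile (no atropisomers). Abbreviations: "arm P" = 2-[4-(5-{2-[3-(benzyloxy)phenyl]ethyl}-2,3-dimethoxyphenoxy)phenyl]ethyl; "arm Q" = the same group with a free 3-hydroxyphenyl in place of 3-(benzyloxy)phenyl.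

**Route**

Step 1
Reactants: 1 3-hydroxy-4,5-dimethoxybenzaldehyde; 2 4-fluorobenzonitrile
Product: 3 4-(5-formyl-2,3-dimethoxyphenoxy)benzonitrile
Conditions: K2CO3, DMF, 110 °C
Reagents that add atoms: none
Why: SNAr; the phenoxide of 1 should displace fluoride para to the nitrile of 2 through a Meisenheimer complex, and the aldehyde is inert to carbonate.

Step 2
Reactants: 3 4-(5-formyl-2,3-dimethoxyphenoxy)benzonitrile
Product: 4 4-(5-ethenyl-2,3-dimethoxyphenoxy)benzonitrile
Conditions: Ph3PCH3Br, KOtBu, THF, 0 °C → rt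
Reagents that add atoms: methyltriphenylphosphonium bromide, C[P+](c1ccccc1)(c1ccccc1)c1ccccc1.[Br-]
Why: Wittig methylenation should turn the ring A aldehyde into the styrene needed for hydroboration; the nitrile does not react with the ylide at this temperature.

Step 3
Reactants: 4 4-(5-ethenyl-2,3-dimethoxyphenoxy)benzonitrile; 5 1-(benzyloxy)-3-bromobenzene
Product: 7 4-(5-{2-[3-(benzyloxy)phenyl]ethyl}-2,3-dimethoxyphenoxy)benzonitrile, via B-alkyl-9-BBN adduct 6 (not isolated)
Conditions: 9-BBN, THF, 0 °C → rt; then Pd(dppf)Cl2 (cat.), aq. K3PO4, DMF, 60 °C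
Reagents that add atoms: none
Why: Anti-Markovnikov hydroboration of the styrene with 9-BBN followed by B-alkyl Suzuki–Miyaura coupling with 5 should give the A–CH2CH2–D bridge in one flask; the nitrile is inert to 9-BBN at room temperature.

Step 4
Reactants: 7 4-(5-{2-[3-(benzyloxy)phenyl]ethyl}-2,3-dimethoxyphenoxy)benzonitrile
Product: 9 4-(5-{2-[3-(benzyloxy)phenyl]ethyl}-2,3-dimethoxyphenoxy)benzaldehyde, via N-diisobutylalumanyl imine 8 (not isolated)
Conditions: DIBAL-H, CH2Cl2, −78 °C; then aq. HCl, 0 °C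
Reagents that add atoms: water, O
Why: DIBAL-H should add once to the nitrile to give the N-aluminated imine, which is hydrolysed to the aldehyde on acidic work-up (nitrile-to-aldehyde reduction); benzyl and aryl ethers are untouched.

Step 5
Reactants: 9 4-(5-{2-[3-(benzyloxy)phenyl]ethyl}-2,3-dimethoxyphenoxy)benzaldehyde
Product: 10 1-(benzyloxy)-3-{2-[3-(4-ethenylphenoxy)-4,5-dimethoxyphenyl]ethyl}benzene
Conditions: Ph3PCH3Br, KOtBu, THF, 0 °C → rt
Reagents that add atoms: methyltriphenylphosphonium bromide, C[P+](c1ccccc1)(c1ccccc1)c1ccccc1.[Br-]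
Why: A second Wittig methylenation should give the ring B styrene for the second bridge.

Step 6
Reactants: 10 1-(benzyloxy)-3-{2-[3-(4-ethenylphenoxy)-4,5-dimethoxyphenyl]ethyl}benzene; 11 3-bromo-5-methoxyphenol
Product: 13 3-methoxy-5-(arm P)phenol, via B-alkyl-9-BBN adduct 12 (not isolated)
Conditions: 9-BBN, THF, 0 °C → rt; then Pd(dppf)Cl2 (cat.), aq. K3PO4 (excess), DMF, 60 °C
Reagents that add atoms: none
Why: Hydroboration/B-alkyl Suzuki–Miyaura coupling should form the B–CH2CH2–C bridge; the free phenol of 11 is carried as its phenoxide by the extra base.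

Step 7
Reactants: 13 3-methoxy-5-(arm P)phenol
Product: 14 3-methoxy-5-(arm P)phenyl N-(propan-2-yl)carbamate
Conditions: i-PrNCO, Et3N (cat.), CH2Cl2, rt
Reagents that add atoms: isopropyl isocyanate, CC(C)N=C=O
Why: Addition of the only free OH to the isocyanate (carbamoylation) should install the group that directs the ortho-silylation and is later removed under mild base.

Step 8
Reactants: 14 3-methoxy-5-(arm P)phenyl N-(propan-2-yl)carbamate
Product: 18 3-methoxy-5-(arm P)-2-(trimethylsilyl)phenyl N-(propan-2-yl)carbamate, via N-silyl carbamate 15 (not isolated), via C4-lithio N-silyl carbamate 16 (not isolated), via N,C-bis(trimethylsilyl) carbamate 17 (not isolated)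
Conditions: TMSOTf, TMEDA, Et2O, 0 °C → rt; n-BuLi, TMEDA, −78 °C; TMSCl, −78 °C → rt; aq. NaHSO4
Reagents that add atoms: chlorotrimethylsilane, C[Si](C)(C)Cl
Why: Directed ortho-metalation; after in situ N-silylation the carbamate on C3 and the methoxy group on C5 should jointly direct n-BuLi to C4, the only position flanked by two directing oxygens, and Me3SiCl quenches the aryllithium, the N-silyl group being lost on aqueous work-up.

Step 9
Reactants: 18 3-methoxy-5-(arm P)-2-(trimethylsilyl)phenyl N-(propan-2-yl)carbamate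
Product: 20 3-methoxy-5-(arm P)-2-(trimethylsilyl)phenyl trifluoromethanesulfonate, via ortho-silyl phenol 19 (not isolated)
Conditions: DBU, Et2NH, MeCN, 40 °C; then PhNTf2, rt
Reagents that add atoms: N-phenylbis(trifluoromethanesulfonimide), FC(F)(F)S(=O)(=O)N(c1ccccc1)S(=O)(=O)C(F)(F)F
Why: DBU-promoted E1cB loss of isopropyl isocyanate (trapped by Et2NH as the urea) should free the hindered phenoxide, which is triflated in the same flask to give the o-silylaryl triflate (aryne precursor).

Step 10
Reactants: 20 3-methoxy-5-(arm P)-2-(trimethylsilyl)phenyl trifluoromethanesulfonate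
Product: 21 3-methoxy-5-(arm Q)-2-(trimethylsilyl)phenyl trifluoromethanesulfonate
Conditions: H2 (1 atm), Pd/C, EtOAc, rt
Reagents that add atoms: none
Why: Hydrogenolysis of the benzyl ether should free the ring D phenol; the aryl triflate and the aryl–SiMe3 bond are inert to H2/Pd–C in neutral ethyl acetate.

Step 11
Reactants: 21 3-methoxy-5-(arm Q)-2-(trimethylsilyl)phenyl trifluoromethanesulfonate
Product: 23 tri-O-methyl 4-deoxy macrocycle (19-membered ring of the target; OMe on both ring A oxygens and on ring C C5; H on ring C C4), via ring C aryne 22 (not isolated)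
Conditions: CsF (excess), MeCN, 50 °C, slow addition of 21 (final ca. 2 mM)
Reagents that add atoms: none
Why: Fluoride attacks SiMe3 on ring C C4 and triflate leaves from C3 to give the aryne C3≡C4 (22); the caesium phenoxide of ring D adds through oxygen to C3 and the C4 carbanion is protonated by the medium, a net insertion of the aryne into the phenol O–H bond. The closest known reaction type is the fluoride-mediated O-arylation of phenols with o-(trimethylsilyl)aryl triflates, used here in ring-closing mode. The 19-membered ring closes in exo fashion, the attacked carbon C3 becoming a ring atom while C4 stays outside the ring, and no stereocentre is formed. The required regioselectivity (O to C3, H to C4) is secured by the C5 methoxy group beside the triple bond, whose inductive pull distorts the aryne so that the distal carbon C3 is the electrophilic end and the negative charge develops on C4 next to oxygen. O- over C-arylation is secured by the loosely paired caesium phenoxide in acetonitrile. Ring closure over oligomerisation is secured by slow addition to excess CsF (very low standing concentration of aryne), one phenol and one aryne per molecule, and two flexible CH2CH2 hinges.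

Step 12
Reactants: 23 tri-O-methyl 4-deoxy macrocycle
Product: 26 tri-O-methyl ether of the target (ring C C4–OH free; OMe on both ring A oxygens and on ring C C5), via C4-lithio macrocycle 24 (not isolated), via C4-dimethoxyboryl macrocycle 25 (not isolated)
Conditions: n-BuLi, TMEDA, THF, −20 → 0 °C; B(OMe)3, −78 °C → rt; H2O2, aq. NaOH, 0 °C
Reagents that add atoms: hydrogen peroxide, OO
Why: Directed ortho-metalation at ring C C4, the only aryl C–H flanked by two ether oxygens (O on C3, OMe on C5), followed by borylation and oxidative C–B to C–O conversion should install the hydroxyl.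

Step 13
Reactants: 26 tri-O-methyl ether of the target
Product: 27 target macrocyclic bis(bibenzyl) CNP0511668.0
Conditions: BBr3 (excess), CH2Cl2, −78 °C → rt; then MeOH/H2O
Reagents that add atoms: none
Why: Lewis-acid demethylation; BBr3 should cleave the three aryl methyl ethers (O–B complexation, bromide attack on methyl), while the two diaryl ethers are not cleaved.

**Compound list**

1 | 3-hydroxy-4,5-dimethoxybenzaldehyde | O=Cc1cc(O)c(OC)c(OC)c1 | starting material
2 | 4-fluorobenzonitrile | N#Cc1ccc(F)cc1 | starting material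
3 | 4-(5-formyl-2,3-dimethoxyphenoxy)benzonitrile | N#Cc1ccc(Oc2cc(C=O)cc(OC)c2OC)cc1 | intermediate
4 | 4-(5-ethenyl-2,3-dimethoxyphenoxy)benzonitrile | N#Cc1ccc(Oc2cc(C=C)cc(OC)c2OC)cc1 | intermediate
5 | 1-(benzyloxy)-3-bromobenzene | Brc1cccc(OCc2ccccc2)c1 | starting material
6 | 4-{5-[2-(9-borabicyclo[3.3.1]nonan-9-yl)ethyl]-2,3-dimethoxyphenoxy}benzonitrile (not isolated) | N#Cc1ccc(Oc2cc(CCB3C4CCCC3CCC4)cc(OC)c2OC)cc1 | intermediate
7 | 4-(5-{2-[3-(benzyloxy)phenyl]ethyl}-2,3-dimethoxyphenoxy)benzonitrile | N#Cc1ccc(Oc2cc(CCc3cccc(OCc4ccccc4)c3)cc(OC)c2OC)cc1 | intermediate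
8 | N-(diisobutylalumanyl)imine of aldehyde 9 (not isolated) | CC(C)C[Al](CC(C)C)N=Cc1ccc(Oc2cc(CCc3cccc(OCc4ccccc4)c3)cc(OC)c2OC)cc1 | intermediate
9 | 4-(5-{2-[3-(benzyloxy)phenyl]ethyl}-2,3-dimethoxyphenoxy)benzaldehyde | O=Cc1ccc(Oc2cc(CCc3cccc(OCc4ccccc4)c3)cc(OC)c2OC)cc1 | intermediate
10 | 1-(benzyloxy)-3-{2-[3-(4-ethenylphenoxy)-4,5-dimethoxyphenyl]ethyl}benzene | C=Cc1ccc(Oc2cc(CCc3cccc(OCc4ccccc4)c3)cc(OC)c2OC)cc1 | intermediate
11 | 3-bromo-5-methoxyphenol | COc1cc(O)cc(Br)c1 | starting material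
12 | B-alkyl-9-BBN adduct of styrene 10 (9-BBN on the terminal carbon; not isolated) | COc1cc(CCc2cccc(OCc3ccccc3)c2)cc(Oc2ccc(CCB3C4CCCC3CCC4)cc2)c1OC | intermediate
13 | 3-methoxy-5-(arm P)phenol | COc1cc(O)cc(CCc2ccc(Oc3cc(CCc4cccc(OCc5ccccc5)c4)cc(OC)c3OC)cc2)c1 | intermediate
14 | 3-methoxy-5-(arm P)phenyl N-(propan-2-yl)carbamate | COc1cc(OC(=O)NC(C)C)cc(CCc2ccc(Oc3cc(CCc4cccc(OCc5ccccc5)c4)cc(OC)c3OC)cc2)c1 | intermediate
15 | N-trimethylsilyl derivative of 14 (not isolated) | COc1cc(OC(=O)N(C(C)C)[Si](C)(C)C)cc(CCc2ccc(Oc3cc(CCc4cccc(OCc5ccccc5)c4)cc(OC)c3OC)cc2)c1 | intermediate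
16 | 15 lithiated at ring C C4, between OMe and the carbamate oxygen (not isolated) | COc1cc(CCc2ccc(Oc3cc(CCc4cccc(OCc5ccccc5)c4)cc(OC)c3OC)cc2)cc(OC(=O)N(C(C)C)[Si](C)(C)C)c1[Li] | intermediate
17 | 3-methoxy-5-(arm P)-2-(trimethylsilyl)phenyl N-(propan-2-yl)-N-(trimethylsilyl)carbamate (not isolated) | COc1cc(CCc2ccc(Oc3cc(CCc4cccc(OCc5ccccc5)c4)cc(OC)c3OC)cc2)cc(OC(=O)N(C(C)C)[Si](C)(C)C)c1[Si](C)(C)C | intermediate
18 | 3-methoxy-5-(arm P)-2-(trimethylsilyl)phenyl N-(propan-2-yl)carbamate | COc1cc(CCc2ccc(Oc3cc(CCc4cccc(OCc5ccccc5)c4)cc(OC)c3OC)cc2)cc(OC(=O)NC(C)C)c1[Si](C)(C)C | intermediate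
19 | 3-methoxy-5-(arm P)-2-(trimethylsilyl)phenol (not isolated) | COc1cc(CCc2ccc(Oc3cc(CCc4cccc(OCc5ccccc5)c4)cc(OC)c3OC)cc2)cc(O)c1[Si](C)(C)C | intermediate
20 | 3-methoxy-5-(arm P)-2-(trimethylsilyl)phenyl trifluoromethanesulfonate | COc1cc(CCc2ccc(Oc3cc(CCc4cccc(OCc5ccccc5)c4)cc(OC)c3OC)cc2)cc(OS(=O)(=O)C(F)(F)F)c1[Si](C)(C)C | intermediate
21 | 3-methoxy-5-(arm Q)-2-(trimethylsilyl)phenyl trifluoromethanesulfonate | COc1cc(CCc2ccc(Oc3cc(CCc4cccc(O)c4)cc(OC)c3OC)cc2)cc(OS(=O)(=O)C(F)(F)F)c1[Si](C)(C)C | intermediate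
22 | ring C aryne: 3-methoxy-5-(arm Q)-1,2-didehydrobenzene, triple bond between ring C C3 and C4 (not isolated) | COC1=CC(CCc2ccc(Oc3cc(CCc4cccc(O)c4)cc(OC)c3OC)cc2)=CC#C1 | intermediate
23 | tri-O-methyl 4-deoxy macrocycle (ring A di-OMe; ring C C5–OMe, C4–H) | COc1cc2cc(c1OC)Oc1ccc(cc1)CCc1cc(OC)cc(c1)Oc1cccc(c1)CC2 | intermediate
24 | 23 lithiated at ring C C4 (not isolated) | COc1cc2cc(c1OC)Oc1ccc(cc1)CCc1cc(OC)c([Li])c(c1)Oc1cccc(c1)CC2 | intermediate
25 | dimethyl boronate of 23 at ring C C4 (not isolated) | COc1cc2cc(c1OC)Oc1ccc(cc1)CCc1cc(OC)c(B(OC)OC)c(c1)Oc1cccc(c1)CC2 | intermediate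
26 | tri-O-methyl ether of the target (ring A di-OMe; ring C C5–OMe, C4–OH) | COc1cc2cc(c1OC)Oc1ccc(cc1)CCc1cc(OC)c(O)c(c1)Oc1cccc(c1)CC2 | intermediate
27 | target macrocyclic bis(bibenzyl) CNP0511668.0 | Oc1cc2cc(c1O)Oc1ccc(cc1)CCc1cc(O)c(O)c(c1)Oc1cccc(c1)CC2 | target

**Count and risks**

Total step count: 13. Longest linear sequence: 13 steps (1 → 27).

Steps most likely to fail, with fallbacks:

Step 11 (ring closure). The short-lived aryne may be consumed between molecules (oligomeric diaryl ethers) or by fluoride or acetonitrile before the 19-membered ring can close. The fallback forms the same C3–O bond by a metal-catalysed coupling and sets out from phenol 13. Triflation (Tf2O, pyridine, CH2Cl2) should give 3-methoxy-5-(arm P)phenyl trifluoromethanesulfonate F1. Hydrogenolysis (H2, Pd/C, EtOAc) should free the ring D phenol to give 3-methoxy-5-(arm Q)phenyl trifluoromethanesulfonate F2. An intramolecular palladium-catalysed C–O coupling (Buchwald–Hartwig etherification: Pd(OAc)2, tBuXPhos, K3PO4, toluene, 100 °C, high dilution) should then close the ring and come back to the route at 23.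

Step 8 (ortho-silylation). Lithiation may occur at other sites (ring A, the benzylic CH2 of the benzyl ether), or n-BuLi may add to the carbamate carbonyl. The fallback builds the isomeric precursor of the same aryne without directed metalation and sets out from styrene 10. Its 9-BBN adduct 12 is coupled with 4-bromo-2-methoxyphenol (Pd(dppf)Cl2, aq. K3PO4) to give 2-methoxy-4-(arm P)phenol F3. Ortho-bromination of the free phenol (NBS, cat. i-Pr2NH, CH2Cl2, 0 °C) should give 2-bromo-6-methoxy-4-(arm P)phenol F4. O-Silylation with hexamethyldisilazane gives the trimethylsilyl ether of F4, F5. Bromine–lithium exchange (n-BuLi, THF, −78 °C) should trigger the 1,3 O→C silyl shift (retro-Brook rearrangement), and triflation of the phenoxide with Tf2O gives 2-methoxy-4-(arm P)-6-(trimethylsilyl)phenyl trifluoromethanesulfonate F6. Hydrogenolysis gives 2-methoxy-4-(arm Q)-6-(trimethylsilyl)phenyl trifluoromethanesulfonate F7. With CsF in MeCN, F7 loses SiMe3 from C3 and triflate from C4, passes through the same aryne 22 and comes back to the route at 23.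

Step 12 (hydroxylation). Metalation may occur at other positions of the macrocycle or stay incomplete, and the electron-rich phenol may be over-oxidised during the peroxide work-up. The fallback brings the C4 oxygen in before ring closure and forms the same C3–O bond by copper catalysis. It sets out from styrene 10 and passes through phenol F3 and bromophenol F4, made as in the fallback for step 8. O-Methylation (MeI, K2CO3, DMF) should give 1-bromo-2,3-dimethoxy-5-(arm P)benzene F8. Debenzylation that spares the aryl bromide (BCl3, pentamethylbenzene, CH2Cl2, −78 °C) should give 1-bromo-2,3-dimethoxy-5-(arm Q)benzene F9. Intramolecular Ullmann ether synthesis (CuI, N,N-dimethylglycine, Cs2CO3, dioxane, 100 °C, high dilution) should give the tetra-O-methyl ether of the target, F10. BBr3 (CH2Cl2, −78 °C → rt) then comes back to the route at the target 27.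

Further compounds
F1 | step 11 | 3-methoxy-5-(arm P)phenyl trifluoromethanesulfonate | COc1cc(OS(=O)(=O)C(F)(F)F)cc(CCc2ccc(Oc3cc(CCc4cccc(OCc5ccccc5)c4)cc(OC)c3OC)cc2)c1
F2 | step 11 | 3-methoxy-5-(arm Q)phenyl trifluoromethanesulfonate | COc1cc(OS(=O)(=O)C(F)(F)F)cc(CCc2ccc(Oc3cc(CCc4cccc(O)c4)cc(OC)c3OC)cc2)c1
F3 | step 8 | 2-methoxy-4-(arm P)phenol | COc1cc(CCc2ccc(Oc3cc(CCc4cccc(OCc5ccccc5)c4)cc(OC)c3OC)cc2)ccc1O
F4 | step 8 | 2-bromo-6-methoxy-4-(arm P)phenol | COc1cc(CCc2ccc(Oc3cc(CCc4cccc(OCc5ccccc5)c4)cc(OC)c3OC)cc2)cc(Br)c1O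
F5 | step 8 | [2-bromo-6-methoxy-4-(arm P)phenoxy]trimethylsilane | COc1cc(CCc2ccc(Oc3cc(CCc4cccc(OCc5ccccc5)c4)cc(OC)c3OC)cc2)cc(Br)c1O[Si](C)(C)C
F6 | step 8 | 2-methoxy-4-(arm P)-6-(trimethylsilyl)phenyl trifluoromethanesulfonate | COc1cc(CCc2ccc(Oc3cc(CCc4cccc(OCc5ccccc5)c4)cc(OC)c3OC)cc2)cc([Si](C)(C)C)c1OS(=O)(=O)C(F)(F)F
F7 | step 8 | 2-methoxy-4-(arm Q)-6-(trimethylsilyl)phenyl trifluoromethanesulfonate | COc1cc(CCc2ccc(Oc3cc(CCc4cccc(O)c4)cc(OC)c3OC)cc2)cc([Si](C)(C)C)c1OS(=O)(=O)C(F)(F)F
F8 | step 12 | 1-bromo-2,3-dimethoxy-5-(arm P)benzene | COc1cc(CCc2ccc(Oc3cc(CCc4cccc(OCc5ccccc5)c4)cc(OC)c3OC)cc2)cc(Br)c1OC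
F9 | step 12 | 1-bromo-2,3-dimethoxy-5-(arm Q)benzene | COc1cc(CCc2ccc(Oc3cc(CCc4cccc(O)c4)cc(OC)c3OC)cc2)cc(Br)c1OC
F10 | step 12 | tetra-O-methyl ether of the target (OMe on both ring A oxygens and on ring C C4 and C5) | COc1cc2cc(c1OC)Oc1ccc(cc1)CCc1cc(OC)c(OC)c(c1)Oc1cccc(c1)CC2
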